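**Plan** (labdane numbering throughout; C5/C10 are the ring-fusion carbons)

- Retrosynthetic cuts, in order: C12–C13 (butenolide removed, B-alkyl Suzuki), C9–C11 (vinyl group, via the C9 enol triflate), the C6 ester, and finally C1–C10 together with C4–C5, which takes ring A off as 4-methylpenta-1,3-diene.
- Enabling feature: ring B carries oxygen at C6, an alkene carbon with a carbon substituent at C9, and methyls on C8 and C10. These are the atoms of 2,6-dimethyl-1,4-benzoquinone, whose methyl-bearing C5=C10 edge is free to accept ring A.
- Forward order: ring B is bought as the quinone and ring A is closed by a catalytic enantioselective Diels–Alder reaction. Then both alkenes are hydrogenated, C5 is equilibrated to the trans fusion, C6 is reduced and acetylated, and C9 is converted to the enol triflate and then to vinyl. The chain is finished by hydroboration and Suzuki coupling with 4-bromofuranone made from tetronic acid.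
- Stereochemistry: C10 comes from the chiral Lewis acid, C5 from thermodynamic epimerisation next to the C6 ketone, and C6 from α-face hydride delivery enforced by the two β-axial methyls (C10 and C4).

Key step: step 1

Assumption: the catalyst from (R)-α,α-diphenylprolinol is taken to expose the enone face that leads to 10S, by analogy with its usual behaviour toward acrylates and quinones; if the sense proves opposite, the catalyst from (S)-diphenylprolinol is used with no other change.

Step 1
Reactants: 1 2,6-dimethyl-1,4-benzoquinone; 2 4-methylpenta-1,3-diene
Product: 3 (4aR,8aS)-2,5,5,8a-tetramethyl-4a,5,8,8a-tetrahydronaphthalene-1,4-dione (cis-fused enedione; labdane numbering: 6,9-dione, Δ2, Δ7, 5β-H, 10β-CH3)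
Conditions: (R)-B-o-tolyl oxazaborolidinium triflimide (20 mol %, from the diphenylprolinol-derived oxazaborolidine and Tf2NH), 2 (3 equiv), CH2Cl2, −78 → −40 °C
Reagents that add atoms: none
Why: The cationic boron binds the quinone oxygen flanked by the two ring C–H groups (the unhindered carbonyl, made more basic by the β-methyls), and the diene adds across one methylated alkene in a concerted, strongly asynchronous, suprafacial [4+2] cycloaddition in which its CH2 terminus bonds first to the methyl-bearing β-carbon (C10) and its dimethylated terminus closes onto the α-carbon (C5). The closest known reaction type is the oxazaborolidinium-catalysed enantioselective Diels–Alder reaction of methyl-substituted 1,4-benzoquinones with acyclic dienes, where a quaternary ring-fusion carbon is likewise formed at the β-position of the coordinated enone. Ring A is closed by intermolecular cycloaddition, both of its new σ-bonds (C1–C10 and C4–C5) arising in this one step. C10 is set by the catalyst, whose aryl group covers one face of the bound enone while an α-C–H···O contact fixes its orientation, and C5 is necessarily cis to the C10 methyl because the addition is suprafacial (it is inverted in step 3). The step needs regioselectivity, enantioselectivity and mono-addition: the first follows from Lewis-acid polarisation of the enone and from avoiding two adjacent quaternary carbons, the second from the catalyst, and the third from the symmetry of the quinone (both methylated alkenes are equivalent) and the lower reactivity of the hindered adduct; endo/exo selectivity is irrelevant because neither diene terminus is stereogenic.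

Step 2
Reactants: 3 cis-fused enedione adduct
Product: 4 cis-fused 4,4,8α,10β-tetramethyldecalin-6,9-dione (5β-H)
Conditions: H2 (1 atm), 10% Pd/C, EtOAc, rt
Reagents that add atoms: none
Why: Heterogeneous hydrogenation saturates both the electron-poor C7=C8 alkene of the enedione and the cis-disubstituted C2=C3 alkene without touching the ketones or the ring fusion; hydrogen should add to C8 from the convex face, but this centre becomes trigonal again in step 6.

Step 3
Reactants: 4 cis-fused dione
Product: 5 trans-fused 4,4,8α,10β-tetramethyldecalin-6,9-dione (5α-H)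
Conditions: NaOMe (0.3 equiv), MeOH, rt; AcOH quench
Reagents that add atoms: none
Why: Reversible enolisation of the C6 ketone toward C5 (thermodynamic epimerisation of an α-stereocentre) should carry the cis adduct into the trans-fused dione, in which ring A is an undistorted chair with C6 and C9 both equatorial, as in the 5α-H 6-oxo compounds of the 4,4,10-trimethyldecalin class that keep their trans fusion under base; C8 settles at the same time with its methyl equatorial, and any residual cis isomer is separated and resubmitted.

Step 4
Reactants: 5 trans-fused dione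
Product: 6 6β-hydroxy-4,4,8α,10β-tetramethyl-trans-decalin-9-one
Conditions: L-Selectride (1.1 equiv), THF, −78 → 0 °C; then NaOH, H2O2, 0 °C
Reagents that add atoms: none
Why: Substrate-controlled, chemoselective ketone reduction: the bulky trialkylborohydride can reach C6 only along the equatorial α-trajectory because the β-face is closed by the syn-axial C10 and C4 methyls, which gives the axial 6β-alcohol, while the C9 carbonyl, wedged between quaternary C10 and tertiary C8, should not react at low temperature.

Step 5
Reactants: 6 6β-hydroxy ketone
Product: 7 6β-acetoxy-4,4,8α,10β-tetramethyl-trans-decalin-9-one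
Conditions: Ac2O, DMAP, pyridine, 60 °C
Reagents that add atoms: acetic anhydride, CC(=O)OC(C)=O
Why: DMAP-catalysed acyl transfer (nucleophilic catalysis) esterifies the hindered axial alcohol, with the neopentyl ketone inert and no stereocentre at risk.

Step 6
Reactants: 7 6β-acetoxy ketone
Product: 8 6β-acetoxy-4,4,8,10β-tetramethyl-5α-Δ8-octalin-9-yl trifluoromethanesulfonate
Conditions: Tf2O, 2,6-di-tert-butyl-4-methylpyridine, CH2Cl2, 0 °C → rt
Reagents that add atoms: trifluoromethanesulfonic anhydride, O=S(=O)(OS(=O)(=O)C(F)(F)F)C(F)(F)F
Why: Electrophilic vinyl triflate formation: O-sulfonylation of the ketone and loss of the only α-hydrogen (C8–H) to the hindered pyridine gives the tetrasubstituted enol triflate without strong base, conditions an acetate is known to survive when ketones next to a methyl-bearing quaternary carbon are triflated.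

Step 7
Reactants: 8 enol triflate
Product: 9 13,14,15,16-tetranorlabda-8,11-dien-6β-yl acetate (9-vinyl diene)
Conditions: tributyl(vinyl)stannane, Pd(PPh3)4 (5 mol %), LiCl, THF, 65 °C
Reagents that add atoms: tributyl(vinyl)stannane, C=C[Sn](CCCC)(CCCC)CCCC
Why: Stille cross-coupling (oxidative addition of the vinyl triflate, chloride-assisted transmetalation, reductive elimination) installs C11–C12, as established for 2,6,6-trisubstituted cyclohexenyl triflates.

Step 8
Reactants: 10 tetronic acid (4-hydroxyfuran-2(5H)-one)
Product: 11 4-bromofuran-2(5H)-one
Conditions: (COBr)2, DMF (cat.), CH2Cl2, 0 °C → rt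
Reagents that add atoms: oxalyl bromide, O=C(Br)C(Br)=O
Why: Vilsmeier-type activation of the vinylogous acid by DMF/oxalyl bromide followed by addition–elimination of bromide gives the β-bromobutenolide.

Step 9
Reactants: 9 9-vinyl diene; 11 4-bromofuran-2(5H)-one
Product: 13 (5S,6R,10S)-6-acetoxylabda-8,13-dien-15,16-olide (6β-acetate; target), via B-alkyl-9-BBN adduct 12 (not isolated)
Conditions: 9-BBN, THF, 0 °C → rt; then 11, PdCl2(dppf) (5 mol %), AsPh3, K3PO4, DMF–H2O, rt → 40 °C
Reagents that add atoms: none
Why: 9-BBN hydroborates only the monosubstituted vinyl group, boron going to terminal C12 while the tetrasubstituted C8=C9 alkene and the acetate are inert, and the primary B-alkyl borane then undergoes B-alkyl Suzuki–Miyaura coupling with the vinylogous acyl bromide under mild phosphate base to form C12–C13.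

**Compound list**

1 | 2,6-dimethyl-1,4-benzoquinone | CC1=CC(=O)C=C(C)C1=O | starting material
2 | 4-methylpenta-1,3-diene | CC(C)=CC=C | starting material
3 | (4aR,8aS)-2,5,5,8a-tetramethyl-4a,5,8,8a-tetrahydronaphthalene-1,4-dione (cis-fused enedione adduct) | O=C1C=C(C)C(=O)[C@@]2(C)CC=CC(C)(C)[C@@H]12 | intermediate
4 | cis-fused 4,4,8α,10β-tetramethyldecalin-6,9-dione (5β-H) | O=C1C[C@@H](C)C(=O)[C@@]2(C)CCCC(C)(C)[C@@H]12 | intermediate
5 | trans-fused 4,4,8α,10β-tetramethyldecalin-6,9-dione (5α-H) | O=C1C[C@@H](C)C(=O)[C@@]2(C)CCCC(C)(C)[C@H]12 | intermediate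
6 | 6β-hydroxy-4,4,8α,10β-tetramethyl-trans-decalin-9-one | O[C@@H]1C[C@@H](C)C(=O)[C@@]2(C)CCCC(C)(C)[C@H]12 | intermediate
7 | 6β-acetoxy-4,4,8α,10β-tetramethyl-trans-decalin-9-one | CC(=O)O[C@@H]1C[C@@H](C)C(=O)[C@@]2(C)CCCC(C)(C)[C@H]12 | intermediate
8 | 6β-acetoxy-4,4,8,10β-tetramethyl-5α-Δ8-octalin-9-yl trifluoromethanesulfonate | CC(=O)O[C@@H]1CC(C)=C(OS(=O)(=O)C(F)(F)F)[C@@]2(C)CCCC(C)(C)[C@H]12 | intermediate
9 | 13,14,15,16-tetranorlabda-8,11-dien-6β-yl acetate | CC(=O)O[C@@H]1CC(C)=C(C=C)[C@@]2(C)CCCC(C)(C)[C@H]12 | intermediate
10 | tetronic acid (4-hydroxyfuran-2(5H)-one) | OC1=CC(=O)OC1 | starting material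
11 | 4-bromofuran-2(5H)-one | BrC1=CC(=O)OC1 | intermediate
12 | B-(6β-acetoxy-13,14,15,16-tetranorlabd-8-en-12-yl)-9-borabicyclo[3.3.1]nonane | CC(=O)O[C@@H]1CC(C)=C(CCB3C4CCCC3CCC4)[C@@]2(C)CCCC(C)(C)[C@H]12 | intermediate
13 | (5S,6R,10S)-6-acetoxylabda-8,13-dien-15,16-olide | CC(=O)O[C@@H]1CC(C)=C(CCC2=CC(=O)OC2)[C@@]2(C)CCCC(C)(C)[C@H]12 | target

**Step count**

Total: 9 steps. Longest linear sequence: 8 steps (steps 1–7 and 9); step 8 prepares the coupling partner.

**Steps most likely to fail**

Step 1. The diene has a cis-methyl on its reacting terminus, so it reaches the s-cis geometry reluctantly and may oligomerise under the cationic Lewis acid before it cycloadds; conversion or enantiomeric purity could then be poor. The fallback adds an activating group to the diene while keeping the same two bond formations. It sets out from 1, which is combined under the same catalyst with 4-methyl-2-(triisopropylsilyloxy)penta-1,3-diene F1, made from mesityl oxide (CC(=O)C=C(C)C) with LDA and TIPSOTf. The 2-silyloxy group raises the HOMO, disfavours the s-trans rotamer and reinforces attack of C1 on C10. This should give the cis-fused adduct bearing a C2 silyl enol ether F2. Hydrogenation over Pd/C reduces only the enedione alkene to the 7,8-dihydro silyl enol ether F3, and aqueous HF in MeCN unmasks the cis-fused 2,6,9-trione F4. The C2 carbonyl is the only one without α-branching, so one equivalent of tosylhydrazide should give the C2 mono-tosylhydrazone F5. Catecholborane followed by NaOAc·3H2O reduces it to the methylene, and the sequence rejoins the route at 4.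

Step 3. The equilibrium may stop at a mixture rich in the cis-fused isomer, because relief of the contact between the C4 methyls and the C6 carbonyl can offset the usual penalty of a cis fusion. The fallback sets the ring-fusion hydrogen by a kinetic syn-addition instead of by equilibration. It sets out from 4, which L-Selectride should reduce at C6 from the convex face to the cis-fused 6α-hydroxy-9-ketone F6. POCl3 in pyridine then eliminates the 6α-oxygen anti to the 5β-hydrogen, giving the Δ5-en-9-one F7 in which C5 is trigonal. BH3·THF adds to the α-face of this alkene, anti to the C10 and C4 β-methyls as with Δ5-steroids, and reduces C9 in the same operation, so that oxidative work-up gives the 5α-H 6α,9β-diol F8. Dess–Martin oxidation of both carbinols under non-enolising conditions returns the trans-fused dione, and the sequence rejoins the route at 5.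

Step 6. O-Triflation of the neopentyl ketone may be sluggish, or the cationic intermediate may rearrange or be intercepted before it loses the C8 proton. The fallback builds the C8=C9 alkene by carbonyl addition and dehydration instead of through an enol triflate. It sets out from 6, to which vinylmagnesium bromide with CeCl3 should add at C9 from the α-face to give the 9α-vinyl-6β,9β-diol F9. Ac2O/DMAP acylates only the secondary alcohol and gives the 6-monoacetate F10. Burgess reagent then dehydrates the tertiary allylic carbinol by syn-elimination with the cis C8 hydrogen, the only β-hydrogen available, and the sequence rejoins the route at 9, bypassing 7 and 8.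

**Further compounds**

F1 | step 1 | 4-methyl-2-(triisopropylsilyloxy)penta-1,3-diene | C=C(O[Si](C(C)C)(C(C)C)C(C)C)C=C(C)C
F2 | step 1 | cis-fused adduct bearing a C2 silyl enol ether | O=C1C=C(C)C(=O)[C@@]2(C)CC(O[Si](C(C)C)(C(C)C)C(C)C)=CC(C)(C)[C@@H]12
F3 | step 1 | 7,8-dihydro silyl enol ether | O=C1C[C@@H](C)C(=O)[C@@]2(C)CC(O[Si](C(C)C)(C(C)C)C(C)C)=CC(C)(C)[C@@H]12
F4 | step 1 | cis-fused 4,4,8α,10β-tetramethyldecalin-2,6,9-trione | O=C1C[C@@H](C)C(=O)[C@@]2(C)CC(=O)CC(C)(C)[C@@H]12
F5 | step 1 | C2 mono-tosylhydrazone of the trione | O=C1C[C@@H](C)C(=O)[C@@]2(C)CC(=NNS(=O)(=O)c3ccc(C)cc3)CC(C)(C)[C@@H]12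
F6 | step 3 | cis-fused 6α-hydroxy-4,4,8α,10β-tetramethyldecalin-9-one | O[C@H]1C[C@@H](C)C(=O)[C@@]2(C)CCCC(C)(C)[C@@H]12
F7 | step 3 | 4,4,8α,10β-tetramethyl-Δ5-octalin-9-one | [C@@H]1(C)CC=C2C(C)(C)CCC[C@]2(C)C1=O
F8 | step 3 | 4,4,8α,10β-tetramethyl-trans-decalin-6α,9β-diol (5α-H) | O[C@H]1C[C@@H](C)[C@H](O)[C@@]2(C)CCCC(C)(C)[C@H]12
F9 | step 6 | 9α-vinyl-4,4,8α,10β-tetramethyl-trans-decalin-6β,9β-diol | O[C@@H]1C[C@@H](C)[C@@](O)(C=C)[C@@]2(C)CCCC(C)(C)[C@H]12
F10 | step 6 | 6β-acetoxy-9α-vinyl-4,4,8α,10β-tetramethyl-trans-decalin-9β-ol | CC(=O)O[C@@H]1C[C@@H](C)[C@@](O)(C=C)[C@@]2(C)CCCC(C)(C)[C@H]12
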